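A direct plan would make the diaryl ether by nucleophilic aromatic substitution and would end with a global deprotection.
The ring A phenol A1 (methyl 5-hydroxy-2,4-bis(methoxymethoxy)-3,6-dimethylbenzoate) would displace fluoride from the ring B fluoroarene A2 (tert-butyl 3-chloro-6-fluoro-5-formyl-4-methoxy-2-methylbenzoate) to give the protected ether A3.
The ether-forming substitution would be weakest: a phenoxide with two ortho substituents would have to attack a carbon flanked by a formyl and a tert-butyl ester group, so the tetra-ortho-substituted ether would form slowly and the aldehyde would compete as electrophile.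
The oxygenation of ring A at C5 would also be weak: formylation, protection and Dakin-type oxidation would spend three operations on one oxygen atom and would depend on aryl migration from a doubly ortho-substituted aldehyde.
The final dealkylation would have to cleave two acetals, a tert-butyl ester and an aryl methyl ether in A3 while sparing the methyl ester, and it would pay for protecting groups that add length but no complexity.

The target is treated as the seco-acid of a depsidone: the ring B carboxyl group and the ring A C4 hydroxyl are the two ends of an opened seven-membered lactone. Joining them first as an ester (the depside chloroatranorin, made from two simple benzoates) turns the diaryl ether bond, from the ring B oxygen to ring A C5, which lies para to the C2 hydroxyl, into an intramolecular dehydrogenative phenol coupling at the only aromatic C–H of the molecule. One operation thus forms the tetra-ortho-substituted ether with no leaving group and no protecting group, and hydroxide then opens the lactone. No substitution at a hindered fluoroarene, no Dakin sequence and no global deprotection remain.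

Key step: step 6

Remark: the target is achiral; the only stereocentre on the route (C5a of intermediate 11) is transient and racemic. Compound 8 (atraric acid) is taken as a commercial fragrance chemical.

Step 1
Reactants: 1 2,4-dihydroxy-6-methylbenzaldehyde
Product: 3 3-chloro-4,6-dihydroxy-2-methylbenzoic acid, via orsellinic acid 2 (not isolated)
Conditions: NaClO2 (1.1 equiv), NH2SO3H (1.2 equiv), THF/H2O, 0 °C → rt, no hypochlorite scavenger
Reagents that add atoms: sodium chlorite, [Na+].[O-]Cl=O
Why: Pinnick (Lindgren) oxidation turns the aldehyde into the acid, and the hypochlorous acid released by the same equation should chlorinate the resorcinol ring by electrophilic aromatic substitution at C3, para to the chelated hydroxyl and ortho to the free one; any isomeric or dichloro by-product would be removed by crystallisation.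

Step 2
Reactants: 3 3-chloro-4,6-dihydroxy-2-methylbenzoic acid
Product: 4 prop-2-enyl 3-chloro-4,6-dihydroxy-2-methylbenzoate
Conditions: allyl bromide (1.05 equiv), KHCO3 (1.1 equiv), DMF, rt
Reagents that add atoms: allyl bromide, C=CCBr
Why: SN2 O-alkylation of the carboxylate, which hydrogencarbonate forms in preference to the phenoxides, gives an ester that can later be removed without acid, strong base or hydrogen.

Step 3
Reactants: 4 prop-2-enyl 3-chloro-4,6-dihydroxy-2-methylbenzoate
Product: 6 prop-2-enyl 3-chloro-5-formyl-4,6-dihydroxy-2-methylbenzoate, via the aryl(chloro)methyl methyl ether 5 (not isolated)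
Conditions: Cl2CHOMe (2 equiv), TiCl4 (3 equiv), CH2Cl2, −10 → 0 °C; then 1 M aq. HCl
Reagents that add atoms: dichloromethyl methyl ether, COC(Cl)Cl; water, O
Why: In this Rieche formylation the titanium phenoxide delivers the electrophile to C5, the single free ring position (ortho to both hydroxyls), and aqueous work-up hydrolyses the α-chloro ether to the doubly chelated aldehyde.

Step 4
Reactants: 6 prop-2-enyl 3-chloro-5-formyl-4,6-dihydroxy-2-methylbenzoate
Product: 7 3-chloro-5-formyl-4,6-dihydroxy-2-methylbenzoic acid
Conditions: Pd(PPh3)4 (3 mol %), p-TolSO2Na (1.2 equiv), THF/MeOH, rt; then cold 1 M aq. HCl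
Reagents that add atoms: none
Why: Tsuji–Trost deallylation, in which zerovalent palladium ionises the allyl ester and the sulfinate captures the π-allyl complex as a sulfone, frees the acid under neutral non-reductive conditions that spare the aldehyde, the aryl chloride and the decarboxylation-prone hydroxy acid.

Step 5
Reactants: 7 3-chloro-5-formyl-4,6-dihydroxy-2-methylbenzoic acid; 8 methyl 2,4-dihydroxy-3,6-dimethylbenzoate (atraric acid)
Product: 10 methyl 4-[(3-chloro-5-formyl-4,6-dihydroxy-2-methylbenzoyl)oxy]-2-hydroxy-3,6-dimethylbenzoate (chloroatranorin), via the O-acylisourea 9 (not isolated)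
Conditions: DCC (1.1 equiv), 8 (1.2 equiv), dry THF/Et2O, 0 °C → rt, under N2
Reagents that add atoms: none
Why: Carbodiimide esterification, in which three of the four phenolic hydroxyls present are chelated to ortho carbonyl groups and only the C4 hydroxyl of 8 is free to attack the O-acylisourea, gives the depside without any protecting group.

Step 6
Reactants: 10 methyl 4-[(3-chloro-5-formyl-4,6-dihydroxy-2-methylbenzoyl)oxy]-2-hydroxy-3,6-dimethylbenzoate
Product: 12 methyl 2-chloro-4-formyl-3,8-dihydroxy-1,6,9-trimethyl-11-oxo-11H-dibenzo[b,e][1,4]dioxepine-7-carboxylate, via the ring A cyclohexadienone 11 (not isolated)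
Conditions: activated MnO2 (10 equiv), dry CHCl3 (0.005 M), rt, dark, under N2
Reagents that add atoms: none
Why: Oxidative phenol coupling (dehydrogenative diaryl ether formation) by MnO2: hydrogen-atom abstraction from a phenolic OH gives an aryloxyl radical, and the O6 radical of the benzoyl ring combines with the ring A radical (spin density at C5, para to the 2-OH), or adds to C5 of the neutral ring before a second oxidation. The closest known reaction types are the MnO2 cyclisation of depsides to depsidones and the para O–C coupling of aryloxyl radicals in poly(phenylene oxide) formation. The seven-membered dioxepinone ring is closed in a 7-endo mode by this O–C bond, the ester holding O6 within reach of C5, to give cyclohexadienone 11. The C5a stereocentre of 11 is transient and is erased when 11 tautomerises to the phenol, so nothing has to be controlled. The step needs O–C over C–C coupling and ring closure over dimerisation: C5 of ring A carries the only aromatic hydrogen of 10, the fully substituted benzoyl ring can react only through oxygen, its 4-OH cannot reach ring A, and high dilution disfavours intermolecular coupling. The aldehyde, the aryl chloride and both esters should not react with MnO2 in dry chloroform.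

Step 7
Reactants: 12 methyl 2-chloro-4-formyl-3,8-dihydroxy-1,6,9-trimethyl-11-oxo-11H-dibenzo[b,e][1,4]dioxepine-7-carboxylate
Product: 13 3-chloro-5-formyl-4-hydroxy-6-[2,4-dihydroxy-5-(methoxycarbonyl)-3,6-dimethylphenoxy]-2-methylbenzoic acid (target)
Conditions: LiOH (4 equiv), degassed THF/H2O, 0 °C → rt, under Ar; then cold 1 M aq. HCl to pH 2
Reagents that add atoms: water (as hydroxide), O
Why: Acyl substitution by hydroxide (saponification) should open the seven-membered aryl ester, which has a phenoxide leaving group, while the methyl ester, flanked by a methyl group and an ortho phenoxide, survives, the same selectivity by which alkali cleaves depsides yet leaves methyl β-orcinolcarboxylate intact.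

## Compound list

1 | 2,4-dihydroxy-6-methylbenzaldehyde (orcinaldehyde) | Cc1cc(O)cc(O)c1C=O | starting material
2 | 2,4-dihydroxy-6-methylbenzoic acid (orsellinic acid, not isolated) | Cc1cc(O)cc(O)c1C(=O)O | intermediate
3 | 3-chloro-4,6-dihydroxy-2-methylbenzoic acid | Cc1c(Cl)c(O)cc(O)c1C(=O)O | intermediate
4 | prop-2-enyl 3-chloro-4,6-dihydroxy-2-methylbenzoate | C=CCOC(=O)c1c(C)c(Cl)c(O)cc1O | intermediate
5 | prop-2-enyl 3-chloro-5-[chloro(methoxy)methyl]-4,6-dihydroxy-2-methylbenzoate (racemic, titanium-bound, not isolated) | C=CCOC(=O)c1c(C)c(Cl)c(O)c(C(Cl)OC)c1O | intermediate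
6 | prop-2-enyl 3-chloro-5-formyl-4,6-dihydroxy-2-methylbenzoate | C=CCOC(=O)c1c(C)c(Cl)c(O)c(C=O)c1O | intermediate
7 | 3-chloro-5-formyl-4,6-dihydroxy-2-methylbenzoic acid (5-chlorohaematommic acid) | Cc1c(Cl)c(O)c(C=O)c(O)c1C(=O)O | intermediate
8 | methyl 2,4-dihydroxy-3,6-dimethylbenzoate (atraric acid) | COC(=O)c1c(C)cc(O)c(C)c1O | starting material
9 | O-(3-chloro-5-formyl-4,6-dihydroxy-2-methylbenzoyl)-N,N'-dicyclohexylisourea (not isolated) | Cc1c(Cl)c(O)c(C=O)c(O)c1C(=O)OC(=NC1CCCCC1)NC1CCCCC1 | intermediate
10 | methyl 4-[(3-chloro-5-formyl-4,6-dihydroxy-2-methylbenzoyl)oxy]-2-hydroxy-3,6-dimethylbenzoate (chloroatranorin) | COC(=O)c1c(C)cc(OC(=O)c2c(C)c(Cl)c(O)c(C=O)c2O)c(C)c1O | intermediate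
11 | methyl 2-chloro-4-formyl-3-hydroxy-1,6,9-trimethyl-8,11-dioxo-5a,8-dihydro-11H-dibenzo[b,e][1,4]dioxepine-7-carboxylate (racemic at C5a, not isolated) | COC(=O)C1=C(C)C2Oc3c(C=O)c(O)c(Cl)c(C)c3C(=O)OC2=C(C)C1=O | intermediate
12 | methyl 2-chloro-4-formyl-3,8-dihydroxy-1,6,9-trimethyl-11-oxo-11H-dibenzo[b,e][1,4]dioxepine-7-carboxylate | COC(=O)c1c(C)c2Oc3c(C=O)c(O)c(Cl)c(C)c3C(=O)Oc2c(C)c1O | intermediate
13 | 3-chloro-5-formyl-4-hydroxy-6-[2,4-dihydroxy-5-(methoxycarbonyl)-3,6-dimethylphenoxy]-2-methylbenzoic acid (achiral) | COC(=O)c1c(C)c(Oc2c(C=O)c(O)c(Cl)c(C)c2C(=O)O)c(O)c(C)c1O | target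

Total step count: 7. Longest linear sequence: 7 steps (1 → 13); compound 8 is bought and enters at step 5.

Steps most likely to fail:

Step 6. The chelated, electron-poor phenols may resist oxidation, the aryloxyl radicals may couple between molecules to give oligomers, or ring A may be oxidised further through an ortho-quinone methide at its C3 methyl group. The fallback sets out from 10 and forms the same ring by cross-coupling instead of dehydrogenation: bromination with NBS in MeCN at 0 °C at the only aromatic C–H would give methyl 5-bromo-4-[(3-chloro-5-formyl-4,6-dihydroxy-2-methylbenzoyl)oxy]-2-hydroxy-3,6-dimethylbenzoate F1, and an intramolecular Ullmann etherification (CuI, picolinic acid, K3PO4, dry dioxane, 80 °C) would close the dioxepinone ring, coming back to the route at 12.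

Step 5. The O-acylisourea of the doubly ortho-substituted acid may rearrange to the unreactive N-acylurea before the hindered phenol attacks, or the hydroxy acid may acylate itself. The fallback sets out from 7 and replaces carbodiimide activation by ketene transfer: acetone, trifluoroacetic anhydride and trifluoroacetic acid would mask the carboxyl and the ortho hydroxyl together as 6-chloro-7-hydroxy-2,2,5-trimethyl-4-oxo-4H-1,3-benzodioxine-8-carbaldehyde F2, and irradiation of F2 at 300 nm in CH2Cl2 in the presence of 8 would expel acetone to give a quinoketene that the free C4 hydroxyl of 8 traps, coming back to the route at 10.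

Step 1. Chlorination may occur between the two hydroxyls or twice, or may outrun the oxidation of the chelated aldehyde, giving mixtures that are hard to separate. The fallback sets out from 1 and reverses the order of the two ring substitutions so that chlorine enters last at the only free position: Pinnick oxidation with 2-methylbut-2-ene as scavenger would give isolated 2, allylation as in step 2 would give prop-2-enyl 2,4-dihydroxy-6-methylbenzoate F3, chelation-controlled Rieche formylation between the hydroxyls would give prop-2-enyl 3-formyl-2,4-dihydroxy-6-methylbenzoate F4, and chlorination with SO2Cl2 in Et2O at 0 °C would come back to the route at 6.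

## Further compounds

F1 | step 6 | methyl 5-bromo-4-[(3-chloro-5-formyl-4,6-dihydroxy-2-methylbenzoyl)oxy]-2-hydroxy-3,6-dimethylbenzoate | COC(=O)c1c(C)c(Br)c(OC(=O)c2c(C)c(Cl)c(O)c(C=O)c2O)c(C)c1O
F2 | step 5 | 6-chloro-7-hydroxy-2,2,5-trimethyl-4-oxo-4H-1,3-benzodioxine-8-carbaldehyde | CC1(C)OC(=O)c2c(C)c(Cl)c(O)c(C=O)c2O1
F3 | step 1 | prop-2-enyl 2,4-dihydroxy-6-methylbenzoate | C=CCOC(=O)c1c(C)cc(O)cc1O
F4 | step 1 | prop-2-enyl 3-formyl-2,4-dihydroxy-6-methylbenzoate | C=CCOC(=O)c1c(C)cc(O)c(C=O)c1O
A1 | direct plan | methyl 5-hydroxy-2,4-bis(methoxymethoxy)-3,6-dimethylbenzoate | COC(=O)c1c(C)c(O)c(OCOC)c(C)c1OCOC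
A2 | direct plan | tert-butyl 3-chloro-6-fluoro-5-formyl-4-methoxy-2-methylbenzoate | COc1c(Cl)c(C)c(C(=O)OC(C)(C)C)c(F)c1C=O
A3 | direct plan | methyl 5-[2-(tert-butoxycarbonyl)-4-chloro-6-formyl-5-methoxy-3-methylphenoxy]-2,4-bis(methoxymethoxy)-3,6-dimethylbenzoate | COC(=O)c1c(C)c(Oc2c(C=O)c(OC)c(Cl)c(C)c2C(=O)OC(C)(C)C)c(OCOC)c(C)c1OCOC
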